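A small charge of free catalyst, 0.5 mol% in the winter run, took starting material down to 48.0% after 40.0 h. As a pseudo-first-order loss that is 0.0183 /h. Per unit of free catalyst, the noon run gives 0.967 times the winter value at the same reading time, although winter held about half the second catalyst of noon.

| flask | starting material | reagent | free catalyst | second catalyst | remark | time |
|---|---|---|---|---|---|---|
| summer | 1.4 M | 1.2 equiv (fed, over 0.10 d) | 0.34 mol% | 2.5 mol% | run made earlier; the fed solution adds 0.25 times the starting volume |  |
| noon | 1.4 M | 1.2 equiv (fed, over 0.10 d) | 0.75 mol% | 2.5 mol% | run made earlier; the fed solution adds 0.25 times the starting volume |  |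
| winter | 1.4 M | 1.2 equiv (fed, over 0.10 d) | 0.5 mol% | 1.2 mol% | run made earlier; the fed solution adds 0.25 times the starting volume |  |
| north-west | 1.4 M | 1.20 equiv (fed, over 0.10 d) | 0.5 mol% | 2.5 mol% | the fed solution adds 0.25 times the starting volume | 2.5 d |
| north | 1.4 M | 1.20 equiv (fed, over 0.30 d) | 0.5 mol% | 2.5 mol% | the fed solution adds 0.25 times the starting volume | 2.5 d |
| east | 1.4 M | 1.20 equiv (fed, over 0.80 d) | 0.5 mol% | 2.5 mol% | the fed solution adds 0.25 times the starting volume | 2.5 d |
| north-east | 1.4 M | 1.20 equiv (fed, over 2.5 d) | 0.5 mol% | 2.5 mol% | the fed solution adds 0.25 times the starting volume | 2.5 d |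
| west | 1.4 M | 1.20 equiv (fed, over 8.0 d) | 0.5 mol% | 2.5 mol% | the fed solution adds 0.25 times the starting volume | 2.5 d |

| run | time / h | target / % | starting material / % |
|---|---|---|---|
| summer | 3.00 | 0.5 | 95.6 |
| summer | 5.00 | 0.1 | 93.4 |
| summer | 8.00 | 1.2 | 89.3 |
| summer | 12.0 | 2.3 | 85.8 |
| summer | 20.0 | 5.7 | 76.2 |
| summer | 40.0 | 8.7 | 60.1 |
| noon | 6.00 | 1.7 | 84.6 |
| noon | 12.0 | 6.4 | 69.8 |
| noon | 20.0 | 11.2 | 57.4 |
| noon | 25.0 | 12.3 | 49.8 |
| noon | 30.0 | 12.7 | 44.4 |
| noon | 40.0 | 14.7 | 34.5 |
| winter | 3.00 | 0 | 93.4 |
| winter | 5.00 | 0.9 | 90.5 |
| winter | 10.0 | 2.5 | 81.5 |
| winter | 20.0 | 5.2 | 67.5 |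
| winter | 40.0 | 8.4 | 48.0 |

(readings scatter by 0.5 percentage points)

- charges are per starting volume, the dose included; the dosed solution carries all of it
- the numbers in the tables scatter by 0.5 percentage points (one standard deviation)
- steps under discussion: starting material + free catalyst <-> free catalyst + intermediate; reagent + second catalyst + intermediate -> second catalyst + target; reagent + target -> over-reaction product
- percentages count the whole charge, also what has not yet gone in
- "hardly changes" means that all values lie within two and a half points (for a concentration: within two and a half percent of the largest)

* amount of target at the end, in percent of the starting material charged for north-west, north, east, north-east, west, in this order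
* the course of these numbers from the first flask to the last (rises, then falls / rises all the way / hardly changes / falls all the way / falls, then rises)

Take the given numbers in turn and ask what an error in each would cost the row. An error in the loss rate moves the intermediate formed, and that step takes no reagent. The loadings and the reagent charge are equal across these flasks, so an error there is the same error in each of them. The feed volume dilutes free catalyst to 80.0% of its strength once the feed is in. The winter rate already carries that dilution, so it errs for the slow feeds. The dosing time, however, runs from 0.10 d to 8.0 d, and it is the setting that separates these flasks.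

So I carry the fed share, 31.2% for west at the end: the part of the reagent charge that has entered by a given time, which is elapsed time over dosing time until the feed stops. For north-east it is 100%. West receives 0.375 equivalents of reagent on the starting material by the end, and east has its whole charge in after a third of the time, so I expect the early flasks close together, a peak near north-east and a lower west, without committing to figures.

The forecast gave 13%, 13.3%, 14.5%, 16% and 12.5%, so rises, then falls, noting that the west feed “delivers only 31% of the reagent by the end”.

The flasks gave 13.2%, 13.3%, 13.7%, 17.8% and 15.2%, so rises, then falls, with the row turning at a dosing time of 3.6 d.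

    starting material + free catalyst ⇌ free catalyst + intermediate (K = 4.10, k = 3.50 /M/h)
    reagent + second catalyst + intermediate → second catalyst + target (k = 1.70 /M²/h)
    reagent + target → over-reaction product (k = 0.0720 /M/h)

At the end of west, the fed share of 31.2% less the 11% of the reagent charge standing in the flask leaves 24.1% of the starting material charged as reagent spent. Target at 15.2% and over-reaction product at 4.48%, counted twice, come to 24.2%. In north-east the fed share reached 100%, and 46% of the reagent charge stood unused, more than in west.

All runs were computed on assumed constants; noise was put on by code.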